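**Retrosynthetic overview**
1. The benzene ring is numbered C1 (CH2SO2CH3 arm), C2 (Br), C3 (OH), C4 (OH), C5 (Br), C6 (Br). The route rests on two features: the vicinal oxygen-bearing carbons C3/C4 are the two carbonyl carbons of an oxalate, and C2 and C5, each ortho to a hydroxyl, can carry CO2Me groups that are later exchanged for bromine.
2. Target 16 comes from catechol diacetate 12 by benzylic bromination of the C1 methyl, sulfinate displacement and deacetylation; 12 comes from tribromomethylcatechol 11.
3. Compound 11 comes from diacid 8 with Br2 (ipso-bromodecarboxylation at C2 and C5, C–H bromination at C6); 8 comes from aromatic diester 7, and 7 from cyclohexadiene 5 by dehydrogenation.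
4. Compound 5 is cut at C4–C5 and C2–C3 (double Claisen) into dimethyl oxalate 3 (C3, C4) and dimethyl 3-methyladipate 2 (C5–C6–C1–C2 plus the C1 methyl).
5. Ring order: the single carbocycle is closed in step 2 and aromatized in step 3; no other ring is formed.

Key step: step 2

Assumption: racemic 3-methyladipic acid is used; its only stereocentre becomes the sp2 carbon C1 on aromatization, and the target is achiral. In step 5 the brominations are drawn with C–H substitution first and the two ipso-substitutions after it; any other order would converge on the same product 11.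

**Route**

Step 1
Reactants: 1 3-methyladipic acid (racemic)
Product: 2 dimethyl 3-methyladipate (racemic)
Conditions: MeOH, H2SO4 (cat.), reflux
Reagents that add atoms: methanol, CO
Why: Fischer esterification driven by the excess of methanol; no sensitive group is present.

Step 2
Reactants: 2 dimethyl 3-methyladipate; 3 dimethyl oxalate
Product: 5 dimethyl 2,3-dihydroxy-5-methylcyclohexa-1,3-diene-1,4-dicarboxylate (racemic bis-enol of the 2,3-dioxo diester), via dimethyl 2-(2-methoxy-2-oxoacetyl)-4-methylhexanedioate 4 (not isolated)
Conditions: NaOMe (2.3 equiv), Et2O, 3 then 2 added, 0 °C to reflux; then cold 2 M HCl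
Reagents that add atoms: none
Why: This is a crossed Claisen condensation followed by a Dieckmann-type closure: methoxide forms the enolate at the less hindered alpha carbon of 2 (future C5), which attacks the non-enolizable, strongly electrophilic oxalate to give 4 (bond C4–C5), and the second enolate, next to the methyl-bearing carbon (future C2), then attacks the remaining oxalyl ester (bond C2–C3). The closest known reaction type is the alkoxide-mediated condensation of dialkyl oxalates with dialkyl glutarates and adipates to cyclic 1,2-dione diesters. The carbocycle closes by a 6-(enolexo)-exo-trig acyl substitution. No new stereocentre persists, because both alpha carbons end as enol carbons, and the inherited methyl-bearing centre stays racemic and is erased in step 3. The step needs chemoselectivity for intermolecular oxalylation and six-ring closure over the five-ring Dieckmann cyclization of 2; every step is reversible under methoxide, oxalate is the better electrophile, and the doubly deprotonated bis(beta-keto ester), expected to separate from ether as its disodium salt, is the thermodynamic sink. The order of the two acylations does not matter, since both regioisomeric mono-adducts converge on 5.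

Step 3
Reactants: 5 dimethyl 2,3-dihydroxy-5-methylcyclohexa-1,3-diene-1,4-dicarboxylate
Product: 7 dimethyl 2,3-dihydroxy-5-methylterephthalate, via dimethyl 1-bromo-3-hydroxy-5-methyl-2-oxocyclohex-3-ene-1,4-dicarboxylate 6 (not isolated)
Conditions: Br2 (1.05 equiv), CHCl3, 0 °C then reflux
Reagents that add atoms: none
Why: Bromination–dehydrobromination aromatization: electrophilic alpha-bromination of the enolized beta-keto ester gives 6, which eliminates HBr and tautomerizes to the catechol with gain of aromaticity, and any over-bromination of the deactivated ring would fall on C6, where bromine is wanted later.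

Step 4
Reactants: 7 dimethyl 2,3-dihydroxy-5-methylterephthalate
Product: 8 2,3-dihydroxy-5-methylterephthalic acid
Conditions: NaOH (6 equiv), H2O/MeOH, reflux, N2; then HCl
Reagents that add atoms: sodium hydroxide, [Na+].[OH-]
Why: Saponification (BAc2 hydrolysis) of both methyl esters, run hot because the salicylate-type esters are deactivated as phenoxides and under nitrogen because the catechol dianion is air-sensitive.

Step 5
Reactants: 8 2,3-dihydroxy-5-methylterephthalic acid
Product: 11 3,4,6-tribromo-5-methylbenzene-1,2-diol, via 5-bromo-2,3-dihydroxy-6-methylterephthalic acid 9 (not isolated), via 4,5-dibromo-2,3-dihydroxy-6-methylbenzoic acid 10 (not isolated)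
Conditions: Br2 (3.3 equiv), AcOH/H2O, 20 to 50 °C
Reagents that add atoms: bromine, BrBr
Why: Electrophilic aromatic bromination at C6 (para to the C3 hydroxyl) is followed by two ipso-bromodecarboxylations at C5 and C2, each ortho to a hydroxyl, the reaction type by which salicylic acid gives 2,4,6-tribromophenol with bromine water; loss of CO2 from each ipso sigma-complex is irreversible.

Step 6
Reactants: 11 3,4,6-tribromo-5-methylbenzene-1,2-diol
Product: 12 3,4,6-tribromo-5-methyl-1,2-phenylene diacetate
Conditions: Ac2O (3 equiv), pyridine, DMAP (cat.), CH2Cl2, 20 °C
Reagents that add atoms: acetic anhydride, CC(=O)OC(C)=O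
Why: Nucleophile-catalysed O-acylation of both phenols masks the oxidation-prone catechol and removes the phenolic hydrogen-atom donors before the radical step.

Step 7
Reactants: 12 3,4,6-tribromo-5-methyl-1,2-phenylene diacetate
Product: 13 3,4,6-tribromo-5-(bromomethyl)-1,2-phenylene diacetate
Conditions: NBS (1.1 equiv), AIBN (cat.), PhCF3, reflux, visible light
Reagents that add atoms: N-bromosuccinimide, O=C1CCC(=O)N1Br
Why: Wohl–Ziegler benzylic bromination; the C1 methyl carries the only benzylic C–H bonds, and 2,6-dibromotoluenes undergo this radical substitution despite the flanking halogens.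

Step 8
Reactants: 13 3,4,6-tribromo-5-(bromomethyl)-1,2-phenylene diacetate; 14 sodium methanesulfinate (CH3SO2Na)
Product: 15 3,4,6-tribromo-5-[(methylsulfonyl)methyl]-1,2-phenylene diacetate
Conditions: CH3SO2Na (1.5 equiv), DMF, 20 to 50 °C
Reagents that add atoms: none
Why: SN2 displacement of the benzylic bromide by the soft sulfur atom of the ambident sulfinate gives the sulfone, while aryl bromides and aryl acetates are inert to this weakly basic nucleophile.

Step 9
Reactants: 15 3,4,6-tribromo-5-[(methylsulfonyl)methyl]-1,2-phenylene diacetate
Product: 16 3,4,6-tribromo-5-[(methylsulfonyl)methyl]benzene-1,2-diol (2,3,6-tribromo-4,5-dihydroxybenzyl methyl sulfone, the target)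
Conditions: HCl (1.25 M in MeOH), 50 °C, N2
Reagents that add atoms: none
Why: Acid-catalysed transesterification (methanolysis) of the two aryl acetates frees the catechol without exposing it or the acidic benzylic sulfone methylene to base.

**Compound list**
1 | 3-methyladipic acid (racemic) | CC(CCC(=O)O)CC(=O)O | starting material
2 | dimethyl 3-methyladipate (racemic) | COC(=O)CC(C)CCC(=O)OC | intermediate
3 | dimethyl oxalate | COC(=O)C(=O)OC | starting material
4 | dimethyl 2-(2-methoxy-2-oxoacetyl)-4-methylhexanedioate (mixture of stereoisomers, present as its sodium enolate) | COC(=O)CC(C)CC(C(=O)OC)C(=O)C(=O)OC | intermediate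
5 | dimethyl 2,3-dihydroxy-5-methylcyclohexa-1,3-diene-1,4-dicarboxylate (racemic; bis-enol of dimethyl 5-methyl-2,3-dioxocyclohexane-1,4-dicarboxylate) | COC(=O)C1=C(O)C(O)=C(C(=O)OC)C(C)C1 | intermediate
6 | dimethyl 1-bromo-3-hydroxy-5-methyl-2-oxocyclohex-3-ene-1,4-dicarboxylate (mixture of stereoisomers) | COC(=O)C1(Br)CC(C)C(C(=O)OC)=C(O)C1=O | intermediate
7 | dimethyl 2,3-dihydroxy-5-methylterephthalate | COC(=O)c1cc(C)c(C(=O)OC)c(O)c1O | intermediate
8 | 2,3-dihydroxy-5-methylterephthalic acid | Cc1cc(C(=O)O)c(O)c(O)c1C(=O)O | intermediate
9 | 5-bromo-2,3-dihydroxy-6-methylterephthalic acid | Cc1c(Br)c(C(=O)O)c(O)c(O)c1C(=O)O | intermediate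
10 | 4,5-dibromo-2,3-dihydroxy-6-methylbenzoic acid | Cc1c(Br)c(Br)c(O)c(O)c1C(=O)O | intermediate
11 | 3,4,6-tribromo-5-methylbenzene-1,2-diol | Cc1c(Br)c(O)c(O)c(Br)c1Br | intermediate
12 | 3,4,6-tribromo-5-methyl-1,2-phenylene diacetate | CC(=O)Oc1c(Br)c(C)c(Br)c(Br)c1OC(C)=O | intermediate
13 | 3,4,6-tribromo-5-(bromomethyl)-1,2-phenylene diacetate | CC(=O)Oc1c(Br)c(CBr)c(Br)c(Br)c1OC(C)=O | intermediate
14 | sodium methanesulfinate | CS(=O)[O-].[Na+] | starting material
15 | 3,4,6-tribromo-5-[(methylsulfonyl)methyl]-1,2-phenylene diacetate | CC(=O)Oc1c(Br)c(CS(C)(=O)=O)c(Br)c(Br)c1OC(C)=O | intermediate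
16 | 3,4,6-tribromo-5-[(methylsulfonyl)methyl]benzene-1,2-diol | CS(=O)(=O)Cc1c(Br)c(O)c(O)c(Br)c1Br | target

**Step count**
Total steps: 9. Longest linear sequence: 9 steps (1 to 16).

**Steps most likely to fail**

Step 2. The adipate may undergo intramolecular Dieckmann cyclization to five-membered beta-keto esters faster than it is oxalylated, or the sequence may stall after the first acylation because the enolate next to the methyl-bearing carbon closes the ring slowly. The fallback sets out from 2 and comes back at 5, replacing the equilibrating alkoxide condensation with an irreversible, non-basic double acylation of a preformed bis-nucleophile. Compound 2 is deprotonated twice in the presence of the silylating agent (LiN(iPr)2 with Me3SiCl as in-situ quench, THF, −78 °C), so that each enolate is trapped before it can cyclize. This should give the bis(silyl ketene acetal) 1,6-dimethoxy-3-methyl-1,6-bis(trimethylsilyloxy)hexa-1,5-diene F1. Treatment of F1 with oxalyl chloride (CH2Cl2, −78 to 20 °C, Me3SiOTf cat.) should acylate the two nucleophilic carbons in turn, the second time intramolecularly, and give 5 after aqueous work-up.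

Step 5. Bromine may oxidize the electron-rich catechol to the ortho-quinone, or the sequence may stop before the second ipso-substitution at the more crowded C2, leaving a carboxyl group in place. The fallback sets out from 8 and comes back at 11, separating decarboxylation from bromination. Diacid 8 is heated in quinoline at about 200 °C, where ipso-protonation ortho to each hydroxyl and loss of CO2 should give 4-methylbenzene-1,2-diol F2. Ordinary threefold electrophilic bromination of F2 at its three free ring positions (Br2, AcOH, 20 °C) should then give 11.

Step 7. Hydrogen abstraction from a methyl group shielded by two ortho bromines may be slow, so that the reaction either does not start or runs on to the benzal bromide. The fallback sets out from 7 and comes back at the target 16, moving the side-chain chemistry ahead of the ring bromination so that the radical step meets an unhindered methyl group.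
- Acetylation of 7 (Ac2O, pyridine, DMAP) should give dimethyl 2,3-diacetoxy-5-methylterephthalate F3.
- Wohl–Ziegler bromination (NBS, AIBN, PhCF3, reflux) should give dimethyl 2,3-diacetoxy-5-(bromomethyl)terephthalate F4.
- Displacement with CH3SO2Na in DMF at 20 °C should give dimethyl 2,3-diacetoxy-5-[(methylsulfonyl)methyl]terephthalate F5.
- Hydrolysis of all four ester groups (aqueous NaOH, reflux, N2, then HCl) should give 2,3-dihydroxy-5-[(methylsulfonyl)methyl]terephthalic acid F6.
- Treatment of F6 with Br2 in aqueous AcOH, as in step 5, should install the three ring bromines by C–H substitution and twofold bromodecarboxylation and deliver 16 directly.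

**Further compounds**
F1 | step 2 | 1,6-dimethoxy-3-methyl-1,6-bis(trimethylsilyloxy)hexa-1,5-diene | COC(O[Si](C)(C)C)=CC(C)CC=C(OC)O[Si](C)(C)C
F2 | step 5 | 4-methylbenzene-1,2-diol | Cc1ccc(O)c(O)c1
F3 | step 7 | dimethyl 2,3-diacetoxy-5-methylterephthalate | COC(=O)c1cc(C)c(C(=O)OC)c(OC(C)=O)c1OC(C)=O
F4 | step 7 | dimethyl 2,3-diacetoxy-5-(bromomethyl)terephthalate | COC(=O)c1cc(CBr)c(C(=O)OC)c(OC(C)=O)c1OC(C)=O
F5 | step 7 | dimethyl 2,3-diacetoxy-5-[(methylsulfonyl)methyl]terephthalate | COC(=O)c1cc(CS(C)(=O)=O)c(C(=O)OC)c(OC(C)=O)c1OC(C)=O
F6 | step 7 | 2,3-dihydroxy-5-[(methylsulfonyl)methyl]terephthalic acid | CS(=O)(=O)Cc1cc(C(=O)O)c(O)c(O)c1C(=O)O
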